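**Plan**

- Ring numbering used throughout: C1 carries the CH2 arm, C2/C3/C6 carry Br, C4/C5 carry OH. The retrosynthesis cuts, in order, the two C3–Br bonds, the two C4–O bonds (each traced back to a C4–CHO group), the C2–Br and C6–Br bonds, the C4–CHO bonds and last one benzylic C–O bond of the central ether.
- Forward, the chain is joined first: 3-hydroxybenzyl alcohol is converted into the symmetric dibenzyl ether (MOM on, Appel, Williamson, MOM off). No ring is formed anywhere; both arene rings are bought.
- Both rings are then elaborated in parallel: formylation at C4, dibromination at C2/C6, exchange of the formyl carbon for oxygen at C4, bromination at C3.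
- Enabling feature: the lone C5 hydroxyl steers bromine to C6 (ortho) and C2 (para), and the formyl group on C4, ortho to O5, is the carbon that is swapped for the C4 oxygen by aryl migration.
- Stereochemistry: the target has no stereogenic element, so nothing has to be set or preserved.

Key step: step 7

Remark: the target SMILES contains no stereocentre, axis or stereogenic double bond; it defines one achiral compound, and the route is planned for exactly that constitution.

**Route**

Step 1
Reactants: 1 3-hydroxybenzyl alcohol
Product: 2 3-(methoxymethoxy)benzyl alcohol
Conditions: MOMCl (1.05 equiv), K2CO3, acetone, 0 °C to rt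
Reagents that add atoms: chloromethyl methyl ether (MOMCl), COCCl
Why: Carbonate deprotonates only the phenol, which is far more acidic than the benzylic alcohol, so the Williamson-type O-alkylation with MOMCl should take place on the phenolic oxygen alone.

Step 2
Reactants: 2 3-(methoxymethoxy)benzyl alcohol
Product: 3 3-(methoxymethoxy)benzyl bromide
Conditions: CBr4, PPh3, CH2Cl2, 0 °C
Reagents that add atoms: carbon tetrabromide, BrC(Br)(Br)Br
Why: The Appel reaction converts the primary benzylic alcohol into the bromide under neutral conditions that the MOM acetal should tolerate.

Step 3
Reactants: 2 3-(methoxymethoxy)benzyl alcohol; 3 3-(methoxymethoxy)benzyl bromide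
Product: 4 bis[3-(methoxymethoxy)benzyl] ether
Conditions: NaH, THF, 0 °C; then 3, cat. n-Bu4NI, rt
Reagents that add atoms: none
Why: Williamson ether synthesis, in which the sodium alkoxide of 2 displaces bromide from the unhindered benzylic bromide 3 by SN2 while the MOM acetals are inert to base.

Step 4
Reactants: 4 bis[3-(methoxymethoxy)benzyl] ether
Product: 5 bis(3-hydroxybenzyl) ether
Conditions: conc. HCl (cat.), MeOH, 50 °C
Reagents that add atoms: none
Why: Acid-catalysed acetal exchange with methanol removes both MOM groups, and the dibenzyl ether should survive because its ring oxygens sit meta to the benzylic carbons and give no cation stabilisation.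

Step 5
Reactants: 5 bis(3-hydroxybenzyl) ether
Product: 7 bis(4-formyl-3-hydroxybenzyl) ether, via bis-salicyl alcohol 6 (not isolated)
Conditions: MgCl2 (anhydrous), Et3N, (CH2O)n, MeCN, reflux; then 1 M HCl
Reagents that add atoms: paraformaldehyde (formaldehyde), C=O
Why: Magnesium-mediated ortho-formylation (Casiraghi–Skattebøl reaction), in which the magnesium phenoxide delivers formaldehyde only ortho to oxygen and the salicyl alkoxide 6 is oxidised by a second formaldehyde through Oppenauer-type hydride transfer; of the two ortho sites the open C4 should be preferred to C6, which is flanked by the CH2 arm, as is usual for 3-substituted phenols.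

Step 6
Reactants: 7 bis(4-formyl-3-hydroxybenzyl) ether
Product: 8 bis(2,6-dibromo-4-formyl-3-hydroxybenzyl) ether
Conditions: Br2 (4.2 equiv), NaOAc, AcOH, rt, dark
Reagents that add atoms: bromine, BrBr
Why: Electrophilic aromatic bromination in which the C5 hydroxyl (ortho/para director) and the C4 formyl group (meta director) both point to C2 and C6, the 3,5-dibromosalicylaldehyde pattern, while C3 stays free and acetate takes up the HBr.

Step 7
Reactants: 8 bis(2,6-dibromo-4-formyl-3-hydroxybenzyl) ether
Product: 10 bis(2,6-dibromo-3,4-dihydroxybenzyl) ether, via bis-formate ester 9 (not isolated)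
Conditions: 30% aq. H2O2 (5 equiv), NaHCO3, degassed THF/H2O, 0 °C to rt, Ar; then aq. Na2S2O3, 1 M HCl to pH 3–4 at 0 °C
Reagents that add atoms: hydrogen peroxide, OO
Why: Dakin oxidation: at about pH 8 the acidic dibromophenol is present as its phenoxide, hydroperoxide adds to each formyl carbon, and in the tetrahedral adduct the aryl group shifts from carbon to the neighbouring peroxide oxygen with loss of hydroxide, which forms the C4–O bond and gives the aryl formate 9; water then cleaves this ester in the same flask to the catechol and formate. The closest known reaction type is the Dakin oxidation of ortho-hydroxybenzaldehydes, 3,5-dibromosalicylaldehydes included, which is a Baeyer–Villiger-type 1,2-shift. No ring is closed and no stereocentre is formed; two C–O bonds arise, one on each ring. The selectivity needed is aryl over hydride migration (hydride migration would give the salicylic acid), and the C5 phenoxide ortho to the migrating carbon secures it by raising the migratory aptitude of the ring. The second requirement is that the product survives: bicarbonate buffering, low temperature and exclusion of air should keep the new C4 phenoxide, which lies para to the benzylic ether, from expelling alkoxide as a quinone methide and keep the catechol from oxidation to the o-quinone.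

Step 8
Reactants: 10 bis(2,6-dibromo-3,4-dihydroxybenzyl) ether
Product: 11 bis(2,3,6-tribromo-4,5-dihydroxybenzyl) ether
Conditions: NBS (2.05 equiv), MeCN, −10 to 0 °C, dark, Ar; aq. Na2S2O3 work-up
Reagents that add atoms: N-bromosuccinimide, O=C1CCC(=O)N1Br
Why: Electrophilic aromatic bromination at the only remaining ring hydrogen, C3, ortho to the new C4 hydroxyl; NBS leaves neutral succinimide in place of HBr, which should spare the acid-sensitive para-hydroxybenzyl ether, and exact stoichiometry at low temperature should disfavour ipso attack at C1.

**Compound list**

1 | 3-hydroxybenzyl alcohol | OCc1cccc(O)c1 | starting material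
2 | 3-(methoxymethoxy)benzyl alcohol | COCOc1cccc(CO)c1 | intermediate
3 | 3-(methoxymethoxy)benzyl bromide | COCOc1cccc(CBr)c1 | intermediate
4 | bis[3-(methoxymethoxy)benzyl] ether | COCOc1cccc(COCc2cccc(OCOC)c2)c1 | intermediate
5 | bis(3-hydroxybenzyl) ether | Oc1cccc(COCc2cccc(O)c2)c1 | intermediate
6 | bis[3-hydroxy-4-(hydroxymethyl)benzyl] ether (bis-salicyl alcohol, present as its magnesium salt) | OCc1ccc(COCc2ccc(CO)c(O)c2)cc1O | intermediate
7 | bis(4-formyl-3-hydroxybenzyl) ether | O=Cc1ccc(COCc2ccc(C=O)c(O)c2)cc1O | intermediate
8 | bis(2,6-dibromo-4-formyl-3-hydroxybenzyl) ether | O=Cc1cc(Br)c(COCc2c(Br)cc(C=O)c(O)c2Br)c(Br)c1O | intermediate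
9 | bis[2,6-dibromo-4-(formyloxy)-3-hydroxybenzyl] ether (bis-formate ester) | O=COc1cc(Br)c(COCc2c(Br)cc(OC=O)c(O)c2Br)c(Br)c1O | intermediate
10 | bis(2,6-dibromo-3,4-dihydroxybenzyl) ether | Oc1cc(Br)c(COCc2c(Br)cc(O)c(O)c2Br)c(Br)c1O | intermediate
11 | bis(2,3,6-tribromo-4,5-dihydroxybenzyl) ether | Oc1c(O)c(Br)c(COCc2c(Br)c(O)c(O)c(Br)c2Br)c(Br)c1Br | target

**Step count**

Total steps: 8. Longest linear sequence: 8 steps (1 → 2 → 3 → 4 → 5 → 7 → 8 → 10 → 11).

**Steps most likely to fail**

Step 7. On the electron-poor dibrominated rings the aryl shift may be slow, so that hydride migration to the carboxylic acid competes. The basic peroxide medium may also induce loss of the benzylic ether from the product phenoxide or over-oxidation of the catechol. Fallback: carry out the carbon-to-oxygen exchange before the halogenation. Setting out from 7, Dakin oxidation of the electron-rich, unbrominated salicylaldehyde (H2O2, NaHCO3, THF/H2O, 0 °C) should give bis(3,4-dihydroxybenzyl) ether F1. Exhaustive bromination of the three free positions of each ring (NBS, 6 equiv, MeCN, 0 °C) would then lead directly to 11, by-passing 8 and 10.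

Step 8. Ipso attack of the brominating agent at C1, ionisation of the para-hydroxybenzyl ether to a quinone methide, or oxidation of the catechol to the o-quinone may compete with substitution at C3. Fallback: make the ether scission deliberate and rebuild the ether last. Setting out from 10, Br2 (2 equiv) in AcOH with added HBr should brominate C3 and cleave the ether to 2,3,6-tribromo-4,5-dihydroxybenzyl bromide F2, two molecules per molecule of 10. Hydrolysis in aqueous acetone would give 2,3,6-tribromo-4,5-dihydroxybenzyl alcohol F3. Acid-catalysed dehydrative self-condensation of F3 (cat. TsOH, toluene, azeotropic removal of water), in which every ring position is blocked so that only O-alkylation by the benzylic hydroxyl is open, returns to the route at 11.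

Step 5. The twofold formylation may stall at the mono-aldehyde when its magnesium salt precipitates, and during the long reflux the salicyl alkoxide stage may condense further with formaldehyde to methoxymethyl or diarylmethane by-products. Fallback: separate the hydroxymethylation from the oxidation. Setting out from 5, boron-templated ortho-hydroxymethylation (PhB(OH)2, (CH2O)n, cat. propionic acid, toluene, reflux with water removal) should give bis[(2-phenyl-4H-1,3,2-benzodioxaborin-7-yl)methyl] ether F4, in which each new CH2–O unit is locked as a cyclic boronate and cannot condense further. Exchange with propane-1,3-diol would free the bis-salicyl alcohol 6, now isolated, and MnO2 in EtOAc at rt should oxidise its two benzylic alcohols, returning to the route at 7.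

**Further compounds**

F1 | step 7 | bis(3,4-dihydroxybenzyl) ether | Oc1ccc(COCc2ccc(O)c(O)c2)cc1O
F2 | step 8 | 2,3,6-tribromo-4,5-dihydroxybenzyl bromide | Oc1c(O)c(Br)c(CBr)c(Br)c1Br
F3 | step 8 | 2,3,6-tribromo-4,5-dihydroxybenzyl alcohol | Oc1c(O)c(Br)c(CO)c(Br)c1Br
F4 | step 5 | bis[(2-phenyl-4H-1,3,2-benzodioxaborin-7-yl)methyl] ether | c1ccc(cc1)B1OCc2ccc(COCc3ccc4COB(c5ccccc5)Oc4c3)cc2O1
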